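Its constants were set for the occasion; the flask was simulated.

At late times the share of bis adduct in bis adduct plus isomer of the product heads for its equilibrium value, 3.57%, and you asked for a quick number with the hunch that 20 h is late enough. I doubt it, and the thing to watch on the repeat is the age of the bis adduct at the moment you sample.

common to all: time 20 h
- south-west: starting material 0.30 M (fed, over 8.0 h); partner 0.300 M; temperature −20 °C; all else is in the flask from the start; the feed brings no volume worth counting
- west: starting material 0.30 M; partner 0.300 M (fed, over 8.0 h); temperature −20 °C; all else is in the flask from the start; the feed brings no volume worth counting
- north: starting material 0.30 M; partner 0.300 M (fed, over 8.0 h); the addition at −40 °C, then warmed to −20 °C; the feed brings no volume worth counting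
- north-east: starting material 0.30 M; partner 0.300 M; temperature −20 °C; everything together at the start

    starting material + partner → single product + by-product (k1 = 0.13 /M/h, Ea1 = 64.0 kJ/mol)
    partner + single product → bis adduct + by-product (k2 = 0.15 /M/h, Ea2 = 56.0 kJ/mol)
    bis adduct ⇌ isomer of the product (K3 = 27, k3 = 0.096 /h, Ea3 = 79.0 kJ/mol, ΔH3 = −17.0 kJ/mol)
    (constants at −20 °C)

1. the flask with the highest share of bis adduct in bis adduct plus isomer of the product ("all alike" if they lie within 1.5 percentage points) (south-west / west / north / north-east / all alike)
2. share of bis adduct in bis adduct plus isomer of the product at the end, south-west
3. share of bis adduct in bis adduct plus isomer of the product at the end, west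
4. share of bis adduct in bis adduct plus isomer of the product at the end, north
5. share of bis adduct in bis adduct plus isomer of the product at the end, north-east

The isomerisation is first order both ways, so at −20 °C it has one relaxation time at any concentration: one over its forward and reverse constants added, 10.0 h. Because 20 h is twice that, I expect a reading under kinetic control, not thermodynamic control.

The concentration to follow is c(single product). It starts at zero, and as a rough assumption of my own I let it climb in a straight line, which has bis adduct form at a rising rate and puts its mean age at about a third of the time since the climb began. My rule, which leaves the equilibrium share aside, is that the share is the exponential of minus mean age over relaxation time. The starting points of the climb are my own choice, with north's at the end of its feed at −40 °C: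

| Flask | Climb begins | My share |
|---|---|---|
| south-west | 4.00 h | 58.8% |
| west | 4.00 h | 58.8% |
| north | 8.0 h | 67.2% |
| north-east | at the start | 51.5% |

So I name north.

The forecast also names north, with 56% for south-west, 56% for west, 66% for north and 50% for north-east, on the ground that “later formation leaves more of it unisomerised”. Its figures for south-west, west, north and north-east each stand lower than mine.

The simulation gives north as highest, with south-west 56.1%, west 57.4%, north 65.5% and north-east 49.5%, so the forecast held. At 8.00 h, north held 1.12% of the starting material charged as single product, against 11.7% in south-west. With the relaxation time, my rule puts north a factor 1.31 above north-east, and the simulated shares stand at a ratio of 1.32.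

Take north again, read at 72.0 h. Counted from 8.0 h, the rule gives 11.8%, and the simulation gives 12.0%.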